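**Retrosynthetic overview**
- The six-membered ring is never built: it is the benzene ring of 2-methylphloroglucinol, dearomatised in the last step by a catalyst-controlled C-prenylation that sets the quaternary centre.
- The CH2 link is cut next: reductive alkylation of 3-methylphlorisobutyrophenone with a cyclopentane β-hydroxy aldehyde.
- Key bond: the tertiary C–O bond of the carbinol, made by face-selective nucleophilic epoxidation of a cyclopentene carbaldehyde; only the α C–O bond of the epoxide is then cleaved reductively.
- The cyclopentane ring is formed first, by ring contraction of (R)-limonene oxide (glycol cleavage, then aldol condensation); limonene supplies the isopropenyl stereocentre.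

Assumption: the target is handled as the enol tautomer drawn in the SMILES (its β-triketone tautomers interconvert, and the descriptor 6R refers to that tautomer); commercial (+)-limonene oxide is the cis/trans mixture derived from (R)-limonene.

**Step 1**
Reactants: 1 (+)-limonene 1,2-oxide [(4R)-1-methyl-4-(prop-1-en-2-yl)-7-oxabicyclo[4.1.0]heptane; cis/trans mixture]
Product: 3 (3R)-6-oxo-3-(prop-1-en-2-yl)heptanal, via trans-diol 2 (not isolated)
Conditions: H5IO6 (1.2 equiv), THF/H2O (2:1), 0 °C to rt
Reagents that add atoms: water, O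
Why: Acid-catalysed epoxide hydrolysis (both epoxide isomers give the trans-diaxial diol 2) followed in the same flask by Malaprade periodate glycol cleavage; the ring stereocentre is not involved and becomes C3 of 3 unchanged.

**Step 2**
Reactants: 3 (3R)-6-oxo-3-(prop-1-en-2-yl)heptanal
Product: 5 (5S)-2-methyl-5-(prop-1-en-2-yl)cyclopent-1-ene-1-carbaldehyde, via aldol adduct 4 (not isolated)
Conditions: piperidine (0.1 equiv), AcOH (0.1 equiv), toluene, reflux, Dean–Stark
Reagents that add atoms: none
Why: Intramolecular aldol condensation through the aldehyde enamine (attack on the methyl ketone closes the five-membered ring) and dehydration of adduct 4; the isopropenyl-bearing centre is not acidic in 3 or 5 and is retained.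

**Step 3**
Reactants: 5 (5S)-2-methyl-5-(prop-1-en-2-yl)cyclopent-1-ene-1-carbaldehyde
Product: 6 (1S,2S,5R)-5-methyl-2-(prop-1-en-2-yl)-6-oxabicyclo[3.1.0]hexane-1-carbaldehyde
Conditions: 30% aq H2O2 (3 equiv), NaOH (0.3 equiv), MeOH, 0 °C
Reagents that add atoms: hydrogen peroxide, OO
Why: Weitz–Scheffer nucleophilic epoxidation: hydroperoxide adds to the β-carbon and the enolate closes onto oxygen on the face opposite the neighbouring isopropenyl group, which forms the tertiary C–O bond that ends as the carbinol of 13 (C5 set as R, C1 as S), while the electron-rich isopropenyl alkene is inert to the peroxide anion.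

**Step 4**
Reactants: 6 (1S,2S,5R)-5-methyl-2-(prop-1-en-2-yl)-6-oxabicyclo[3.1.0]hexane-1-carbaldehyde
Product: 8 (1S,2R,5R)-2-hydroxy-2-methyl-5-(prop-1-en-2-yl)cyclopentane-1-carbaldehyde, via C1-epimeric aldehyde 7 (not isolated)
Conditions: SmI2 (2.1 equiv), THF/MeOH, −90 °C, 10 min; pH 7 buffer; then DBU (0.1 equiv), CH2Cl2, 0 °C
Reagents that add atoms: none
Why: Samarium diiodide reduction of an α,β-epoxy carbonyl compound: electron transfer to the formyl group gives a ketyl whose α C–O bond cleaves, a second electron and MeOH give the aldol with the β C–O bond and its configuration untouched, and the kinetic C1 epimer 7 is equilibrated by DBU through the enol to 8, whose formyl group is trans to both the isopropenyl and the methyl group.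

**Step 5**
Reactants: 9 2-methylbenzene-1,3,5-triol (2-methylphloroglucinol)
Product: 10 2-methyl-1-(2,4,6-trihydroxy-3-methylphenyl)propan-1-one
Conditions: isobutyryl chloride (1.1 equiv), AlCl3 (3.5 equiv), PhNO2/CH2Cl2, 0 °C to 40 °C; aq HCl
Reagents that add atoms: isobutyryl chloride (2-methylpropanoyl chloride), CC(C)C(Cl)=O
Why: Friedel–Crafts C-acylation; the two open ring positions of 9 are equivalent and the first acyl group deactivates the ring against a second acylation, and no stereocentre is involved.

**Step 6**
Reactants: 8 (1S,2R,5R)-2-hydroxy-2-methyl-5-(prop-1-en-2-yl)cyclopentane-1-carbaldehyde, 10 2-methyl-1-(2,4,6-trihydroxy-3-methylphenyl)propan-1-one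
Product: 12 2-methyl-1-[2,4,6-trihydroxy-3-{[(1S,2R,5R)-2-hydroxy-2-methyl-5-(prop-1-en-2-yl)cyclopentyl]methyl}-5-methylphenyl]propan-1-one, via ortho-quinone methide 11 (not isolated)
Conditions: L-proline (0.2 equiv), Hantzsch ester (diethyl 2,6-dimethyl-1,4-dihydropyridine-3,5-dicarboxylate, 1.3 equiv), CH2Cl2/EtOH, rt
Reagents that add atoms: none
Why: Three-component reductive alkylation (Knoevenagel-type condensation, then transfer hydrogenation): the only free ring carbon of 10 condenses with the aldehyde to ortho-quinone methide 11, which takes hydride from the Hantzsch ester at the exocyclic carbon and rearomatises; no new stereocentre is formed, and C1 of the cyclopentane (trans, thermodynamic) is fixed once the formyl carbon has become CH2.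

**Step 7**
Reactants: 12 2-methyl-1-[2,4,6-trihydroxy-3-{[(1S,2R,5R)-2-hydroxy-2-methyl-5-(prop-1-en-2-yl)cyclopentyl]methyl}-5-methylphenyl]propan-1-one
Product: 13 (6R)-3,5-dihydroxy-4-{[(1S,2R,5R)-2-hydroxy-2-methyl-5-(prop-1-en-2-yl)cyclopentyl]methyl}-6-methyl-6-(3-methylbut-2-en-1-yl)-2-(2-methylpropanoyl)cyclohexa-2,4-dien-1-one (CNP0261875.1)
Conditions: Pd2(dba)3·CHCl3 (2.5 mol %), (S,S)-DACH-phenyl Trost ligand [N,N'-((1S,2S)-cyclohexane-1,2-diyl)bis(2-(diphenylphosphanyl)benzamide), 7.5 mol %], prenyl acetate (1.05 equiv), Et3N (1.2 equiv), CH2Cl2, 0 °C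
Reagents that add atoms: prenyl acetate (3-methylbut-2-en-1-yl acetate), CC(C)=CCOC(C)=O
Why: Proposed new method: a zerovalent-palladium asymmetric allylic alkylation in which the prochiral nucleophile is the hexasubstituted acylphloroglucinolate of 12 — the chiral palladium complex ionises prenyl acetate to a cationic π-(1,1-dimethylallyl)palladium species, the triethylammonium phenolate (deprotonated at the OH para to the acyl group) attacks outer-sphere with its methyl-bearing carbon at the unsubstituted allyl terminus (the only terminus a fully substituted carbon can reach, so the prenyl group arrives linear), the carbon carrying the branched cyclopentylmethyl group is too hindered to compete, O-prenyl ethers re-ionise under the catalyst and funnel to the C-alkylated non-aromatic triketone that cannot rearomatise, and the ligand amide N–H hydrogen-bonds the phenolate oxygen so that the acyl-chelated flank and the alkyl flank of the ring are told apart in the chiral pocket and one face of the methyl-bearing carbon is exposed, the cyclopentane stereocentres five bonds away exerting little bias (catalyst control; the ligand hand that gives 6R is fixed in the first pair of runs, the (S,S) ligand being the starting choice); the closest known reaction types are Trost-type palladium-catalysed asymmetric allylic alkylation of prochiral carbon nucleophiles, including asymmetric allylic dearomatisation of naphthols, and the non-asymmetric base-mediated dearomative C-prenylation of acylphloroglucinols.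

**Compound list**
1 | (+)-limonene 1,2-oxide, (4R)-1-methyl-4-(prop-1-en-2-yl)-7-oxabicyclo[4.1.0]heptane, cis/trans mixture | C=C(C)[C@H]1CC2OC2(C)CC1 | starting material
2 | (1S,2S,4R)-1-methyl-4-(prop-1-en-2-yl)cyclohexane-1,2-diol (trans-diol) | C=C(C)[C@@H]1CC[C@](C)(O)[C@@H](O)C1 | intermediate (not isolated)
3 | (3R)-6-oxo-3-(prop-1-en-2-yl)heptanal | C=C(C)[C@@H](CC=O)CCC(C)=O | intermediate
4 | (5R)-2-hydroxy-2-methyl-5-(prop-1-en-2-yl)cyclopentane-1-carbaldehyde, aldol adduct, mixture at C1 and C2 | C=C(C)[C@@H]1CCC(C)(O)C1C=O | intermediate (not isolated)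
5 | (5S)-2-methyl-5-(prop-1-en-2-yl)cyclopent-1-ene-1-carbaldehyde | C=C(C)[C@@H]1CCC(C)=C1C=O | intermediate
6 | (1S,2S,5R)-5-methyl-2-(prop-1-en-2-yl)-6-oxabicyclo[3.1.0]hexane-1-carbaldehyde (epoxide oxygen trans to isopropenyl) | C=C(C)[C@@H]1CC[C@@]2(C)O[C@@]12C=O | intermediate
7 | (1R,2R,5R)-2-hydroxy-2-methyl-5-(prop-1-en-2-yl)cyclopentane-1-carbaldehyde (formyl cis to isopropenyl) | C=C(C)[C@@H]1CC[C@@](C)(O)[C@@H]1C=O | intermediate (not isolated)
8 | (1S,2R,5R)-2-hydroxy-2-methyl-5-(prop-1-en-2-yl)cyclopentane-1-carbaldehyde (formyl trans to isopropenyl, cis to OH) | C=C(C)[C@@H]1CC[C@@](C)(O)[C@H]1C=O | intermediate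
9 | 2-methylbenzene-1,3,5-triol (2-methylphloroglucinol) | Cc1c(O)cc(O)cc1O | starting material
10 | 2-methyl-1-(2,4,6-trihydroxy-3-methylphenyl)propan-1-one | CC(C)C(=O)c1c(O)cc(O)c(C)c1O | intermediate
11 | 3,5-dihydroxy-6-{[(1S,2R,5R)-2-hydroxy-2-methyl-5-(prop-1-en-2-yl)cyclopentyl]methylidene}-2-methyl-4-(2-methylpropanoyl)cyclohexa-2,4-dien-1-one (ortho-quinone methide) | C=C(C)[C@@H]1CC[C@@](C)(O)[C@H]1C=C1C(=O)C(C)=C(O)C(C(=O)C(C)C)=C1O | intermediate (not isolated)
12 | 2-methyl-1-[2,4,6-trihydroxy-3-{[(1S,2R,5R)-2-hydroxy-2-methyl-5-(prop-1-en-2-yl)cyclopentyl]methyl}-5-methylphenyl]propan-1-one | C=C(C)[C@@H]1CC[C@@](C)(O)[C@H]1Cc1c(O)c(C)c(O)c(C(=O)C(C)C)c1O | intermediate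
13 | (6R)-3,5-dihydroxy-4-{[(1S,2R,5R)-2-hydroxy-2-methyl-5-(prop-1-en-2-yl)cyclopentyl]methyl}-6-methyl-6-(3-methylbut-2-en-1-yl)-2-(2-methylpropanoyl)cyclohexa-2,4-dien-1-one | C=C(C)[C@@H]1CC[C@@](C)(O)[C@H]1CC1=C(O)[C@@](C)(CC=C(C)C)C(=O)C(C(=O)C(C)C)=C1O | target

**Step count and risks**
Total steps: 7. Longest linear sequence: 6 (steps 1, 2, 3, 4, 6, 7 from compound 1); step 5 is a one-step side branch.

Step 7 (the proposed new step) is the most likely to fail. The risks are low diastereoselectivity, alkylation at oxygen or at the other alkylated ring carbon, and a second prenylation of the more acidic product. The fallback uses known chemistry, sets out from 12 and comes back at 13. The phenolate of 12 is alkylated without a catalyst (prenyl bromide 1.0 equiv, NaOMe, MeOH, −20 °C to 0 °C), the classical dearomative C-prenylation of alkylated acylphloroglucinols. It gives 13 together with its C6 epimer, (6S)-3,5-dihydroxy-4-{[(1S,2R,5R)-2-hydroxy-2-methyl-5-(prop-1-en-2-yl)cyclopentyl]methyl}-6-methyl-6-(3-methylbut-2-en-1-yl)-2-(2-methylpropanoyl)cyclohexa-2,4-dien-1-one F5, in roughly equal amounts. Because the cyclopentane unit is enantiopure the two are diastereomers, and 13 is obtained by preparative reversed-phase HPLC. Stereocontrol by the catalyst is thus replaced by an unselective alkylation plus diastereomer separation.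

Step 4 is the second risk. The product aldehyde may be over-reduced, the aldol may lose water back to 5, or the C1 equilibration may be incomplete. The fallback sets out from 6 and comes back at 8, and replaces the electron-transfer reduction by an internal redox at the ester oxidation level. Compound 6 undergoes N-heterocyclic-carbene-catalysed redox esterification (3-benzyl-5-(2-hydroxyethyl)-4-methylthiazolium chloride 10 mol %, iPr2NEt, MeOH, CH2Cl2, 30 °C), in which the carbene adduct opens the epoxide at the α-carbon and methanol traps the acyl azolium. After equilibration at C1 with catalytic NaOMe in MeOH if needed, this gives methyl (1S,2R,5R)-2-hydroxy-2-methyl-5-(prop-1-en-2-yl)cyclopentane-1-carboxylate F1. LiAlH4 (THF, 0 °C) reduces it to (1R,2R,3R)-2-(hydroxymethyl)-1-methyl-3-(prop-1-en-2-yl)cyclopentan-1-ol F2. Oxidation of the primary alcohol only (TEMPO 10 mol %, PhI(OAc)2, CH2Cl2, rt) then gives 8.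

Step 6 is the third risk. Under amine catalysis 8 may lose water back to 5 or undergo retro-aldol cleavage, and the hindered aldehyde may condense slowly. The fallback sets out from 8 and comes back at 12, carrying the tertiary alcohol through the union as a silyl ether so that it cannot take part in retro-aldol cleavage. Silylation (TESOTf, 2,6-lutidine, CH2Cl2, −78 °C) gives (1S,2R,5R)-2-methyl-5-(prop-1-en-2-yl)-2-[(triethylsilyl)oxy]cyclopentane-1-carbaldehyde F3. The same reductive alkylation with 10 gives 2-methyl-1-[2,4,6-trihydroxy-3-methyl-5-({(1S,2R,5R)-2-methyl-5-(prop-1-en-2-yl)-2-[(triethylsilyl)oxy]cyclopentyl}methyl)phenyl]propan-1-one F4. Desilylation (TBAF, AcOH, THF, 0 °C) returns 12.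

**Further compounds**
F1 | step 4 | methyl (1S,2R,5R)-2-hydroxy-2-methyl-5-(prop-1-en-2-yl)cyclopentane-1-carboxylate | C=C(C)[C@@H]1CC[C@@](C)(O)[C@H]1C(=O)OC
F2 | step 4 | (1R,2R,3R)-2-(hydroxymethyl)-1-methyl-3-(prop-1-en-2-yl)cyclopentan-1-ol | C=C(C)[C@@H]1CC[C@@](C)(O)[C@H]1CO
F3 | step 6 | (1S,2R,5R)-2-methyl-5-(prop-1-en-2-yl)-2-[(triethylsilyl)oxy]cyclopentane-1-carbaldehyde | C=C(C)[C@@H]1CC[C@@](C)(O[Si](CC)(CC)CC)[C@H]1C=O
F4 | step 6 | 2-methyl-1-[2,4,6-trihydroxy-3-methyl-5-({(1S,2R,5R)-2-methyl-5-(prop-1-en-2-yl)-2-[(triethylsilyl)oxy]cyclopentyl}methyl)phenyl]propan-1-one | C=C(C)[C@@H]1CC[C@@](C)(O[Si](CC)(CC)CC)[C@H]1Cc1c(O)c(C)c(O)c(C(=O)C(C)C)c1O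
F5 | step 7 | (6S)-3,5-dihydroxy-4-{[(1S,2R,5R)-2-hydroxy-2-methyl-5-(prop-1-en-2-yl)cyclopentyl]methyl}-6-methyl-6-(3-methylbut-2-en-1-yl)-2-(2-methylpropanoyl)cyclohexa-2,4-dien-1-one | C=C(C)[C@@H]1CC[C@@](C)(O)[C@H]1CC1=C(O)[C@](C)(CC=C(C)C)C(=O)C(C(=O)C(C)C)=C1O
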